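(The earlier runs and the new flask are simulated from invented constants, and the scatter is random.)

Take time as the axis and read the flask as an area under a curve. Solid substrate dissolves into starting material, the enzyme turns starting material into product, and the product made so far should follow the area under the starting-material curve.

the same everywhere: solid substrate 0.10 M
- Friday's: enzyme 0.01 mol%; the very flask that is asked about, followed so far
- Thursday's: enzyme 0.0067 mol%; run made earlier
- flask: enzyme 0.01 mol%; time 20 min

| run | time / min | product / % | starting material / % |
|---|---|---|---|
| Friday's | 0.500 | 0 | 3.9 |
| Friday's | 0.833 | 0 | 6.6 |
| Friday's | 1.50 | 0 | 11.9 |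
| Friday's | 3.00 | 1.7 | 22.2 |
| Friday's | 6.00 | 2.9 | 36.9 |
| Thursday's | 1.33 | 1.4 | 10.9 |
| Thursday's | 4.00 | 2.4 | 25.9 |
| Thursday's | 6.00 | 2.3 | 37.9 |
| Thursday's | 10.0 | 5.3 | 50.1 |
| Thursday's | 15.0 | 8.3 | 61.4 |

(readings scatter by 1 percentage point)

- how much product there is at 20 min, in percent of the solid substrate charged
- concentration of starting material in solution at 2.0 min, in percent of saturation
- the change that raises the amount of product at 20 min, in percent of the solid substrate charged most ("none" if none brings more than 2 percentage points) (south-west / north / north-east / none)
- amount of product at 20 min, in percent of the solid substrate charged, after south-west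

- south-west: doubling the amount of enzyme, all else as stated
- north: doubling the solubility of the solid substrate, all else as stated
- north-east: doubling the dissolution coefficient of the solid substrate, all else as stated

- given per volume of solution although it is solid: solid substrate
- the earlier runs were read with a standard deviation of 1 percentage point
- on the list of suspects stand: starting material + enzyme -> product + enzyme; solid substrate <-> starting material
- at the start none of the solid substrate is in solution
- starting material means what is dissolved; the solid is not counted in it

Name the ratio of product to that area the conversion constant, treating the step as pseudo-first-order at a fixed enzyme loading. Get it in two ways. Friday's trapezoids give an area of 1.23 min of whole charge, and its last product reading gives 0.0236 min⁻¹. Thursday's area is 5.75 min, and scaled to Friday's loading it gives 0.0215 min⁻¹. The two runs agree within the scatter. Keep Thursday's value, since Friday's rests on 2.9 %, a smaller reading than Thursday's 8.3 %, with the same scatter of 1 percentage point.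

Now read the dissolving. The first Friday reading gives an early rate of 0.0780 min⁻¹ of the charge. Thursday's late rise of starting material plus product then gives a dissolution coefficient of 0.0886 min⁻¹ and a saturation of 88.0 %. Ignore the enzyme's drain and the area yields 20.2 % of product at 20 min. Put the drain back, adding the constant to the coefficient to get 0.110 min⁻¹, and this reckoning falls to 18.2 %. It has 81.3 % of the charge dissolved by then, so solid remains. It also puts 15.9 % of saturation at 2.0 min.

The forecast says 18 % (15 % to 21 %), 16.5 % of saturation (14 % to 20 %), and south-west as the best change, giving 33 % (27 % to 38 %). In its words: “South-west wins, though saturation kinetics could narrow its lead.”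

The flask gives 21.6 % of product at 20 min. Its starting material stands at 16.2 % of saturation at 2.0 min. The best change is south-west, with 38.4 % of product after it.

    starting material + enzyme → product + enzyme, rate k1*[starting material]^1.5*[enzyme]/(1 + ([starting material]/Kh1)^1.5) (0.100 M, k = 260 M⁻¹·⁵ s⁻¹)
    solid substrate ⇌ starting material, rate k2*(cs2 - [starting material]) while solid is left; crystals form when [starting material] > cs2 (solubility = 0.0900 M, k = 0.00150 s⁻¹)

The flask made more product than the reckoned 18.2 %, and over the reckoned area its 21.6 % asks for a constant of 0.0255 min⁻¹. Carry Thursday's constant to the neighbour with 0.40 M of solid substrate at the same loading. Multiply the constant by 4.00 to get 0.0862 min⁻¹, and divide the saturation share by the same factor to get 22.0 %. Starting material then levels near 11.2 % of that larger charge, and product reaches 14.0 % at 20 min. That neighbour holds 10.5 % of starting material and 15.5 % of product.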